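In a one-step world an electrophile meets a nucleophile, the free base takes the acid set free, and one line of arithmetic ends the matter; this flask has more steps than that.

electrophile 20 mM; nucleophile 0.800 equiv; free base 1.00 equiv; time 5.0 min

    electrophile + nucleophile ⇌ acid set free + target (K1 = 1.1, k1 = 1.3 M⁻¹ s⁻¹)
    nucleophile + acid set free ⇌ protonated nucleophile, settled at all times (K2 = 7500 M⁻¹)
    acid set free + free base ⇌ salt of the base, settled at all times (K3 = 64000 M⁻¹)
    nucleophile + target → over-reaction product (k4 = 2.1 M⁻¹ s⁻¹)
    electrophile + target → side product (k5 = 2.3 M⁻¹ s⁻¹)

- part of the electrophile that has reacted at 5.0 min
- share of the unused nucleophile that is free and not bound as protonated nucleophile, at 5.0 min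

The two acid balances share the acid set free, so I divide them and it drops out: protonated nucleophile over nucleophile equals X times salt of the base over free base. Here X, the exchange ratio 0.117, is the constant for the nucleophile binding acid over the constant for the free base binding it. So the free share of the unused nucleophile is fr = 1/(1 + X·S/F), with S the salt and F the free base. The free base binds first, because 1300 exceeds 120. I therefore take S as n, the acid released, and F as the charge minus n.

I solve two ends for c, the part of the electrophile that has reacted. If the target stands, the first step runs forward by its second-order law. If an electrophile takes each target at once, two electrophiles go per acid.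

Target stands: c = 76.0%, n = 15.2 mM, fr = 73.0%

Target eaten: c up to 100%, n = 10.0 mM, fr = 89.5%

The target's half-life against the electrophile as charged, 0.25 min, is far shorter than 5.0 min, so I lean to the second end. But the nucleophile takes target too. By the charged rates I estimate that a share f = 0.578 goes to side product; on that share the nucleophile is the limiting reagent, so I reckon n from its charge.

n = 11.3 mM, c = 88.8%, fr = 86.9%

The forecast gives c 89% (84% to 93%) and fr 87.5% (86% to 89%), slightly above my fr; its grounds are that “only about one eighth of the remaining nucleophile is protonated”.

The flask gives c 89.4% and fr 87.4%, inside both ranges. At that time the flask keeps 5.5% of its nucleophile unbound, less than the 45% of its free base. With 11.0 mM of salt against that free base, X gives 0.144 bound per free nucleophile. In the neighbour with 2.00 equiv of nucleophile, 14.0 mM of salt and 30.1% of the charged free base give 78.6%, and that flask shows fr 78.6%.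

The constants used here are made up; what happens was integrated by code.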